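Which flask makes the most target in the time allowed, and how much does each one make?

| flask | substrate | reagent | free catalyst | temperature | time |
|---|---|---|---|---|---|
| summer | 0.80 M | 1.20 M | 2.2 mM | 80 °C | 30 h |
| winter | 0.80 M | 1.20 M | 2.2 mM | 50 °C | 30 h |
| dawn | 0.80 M | 1.20 M | 2.2 mM | 110 °C | 30 h |
| midnight | 0.80 M | 1.20 M | 2.2 mM | 140 °C | 30 h |

    reagent + free catalyst → catalyst intermediate A (k1 = 480 M⁻¹ h⁻¹, Ea1 = 58.0 kJ mol⁻¹)
    catalyst intermediate A ⇌ by-product + catalyst intermediate B (K2 = 1.5 M, k2 = 14 h⁻¹, Ea2 = 101 kJ mol⁻¹, ΔH2 = −12.0 kJ mol⁻¹)
    substrate + catalyst intermediate B ⇌ catalyst intermediate C (K3 = 0.63 M⁻¹, k3 = 650 M⁻¹ h⁻¹, Ea3 = 65.0 kJ mol⁻¹, ΔH3 = 0 kJ mol⁻¹)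
    catalyst intermediate C → free catalyst + target (k4 = 6.4 h⁻¹, Ea4 = 104 kJ mol⁻¹)
    substrate + by-product → side product (k5 = 0.0068 M⁻¹ h⁻¹, Ea5 = 92.0 kJ mol⁻¹)
    2 substrate → homo dimer (k6 = 9.4 × 10⁻⁶ M⁻¹ h⁻¹, Ea6 = 110 kJ mol⁻¹)
    catalyst intermediate A + by-product → spent catalyst (k7 = 0.0071 M⁻¹ h⁻¹, Ea7 = 87.0 kJ mol⁻¹)
    (constants at 110 °C)

- the best flask by amount of target, in percent of the substrate charged; "all alike" if 1.5 percentage points covers them all (summer / winter / dawn / midnight / all alike)
- amount of target at the end, in percent of the substrate charged, summer
- amount of target at the end, in percent of the substrate charged, winter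
- amount of target at the end, in percent of the substrate charged, dawn
- amount of target at the end, in percent of the substrate charged, midnight

- a species is counted by the substrate in it: one homo dimer counts as two
- for a step with 2 of a species take k times the square, and two of it per event
- at 110 °C the constants are as listed, elsewhere as the activation energies and enthalpies make them

We ask first where the catalyst waits. In the dawn flask, catalyst intermediate C returns to catalyst intermediate B at 1030 h⁻¹, which is 161 times faster than it releases target at 6.4 h⁻¹. So we take the binding as settled, a pre-equilibrium, and reckon with what it leaves free. At the charge, the binding constant times [substrate] is 0.504. This is the pairing ratio, [catalyst intermediate C] over [catalyst intermediate B] with the binding at balance. The binding has enthalpy 0 kJ mol⁻¹, so its constant does not move with temperature.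

Then how fast does the round turn? The pairing ratio puts a share 0.335 of those two forms in catalyst intermediate C. In the dawn flask, release therefore runs at 2.14 h⁻¹ per catalyst held in those two forms. That is slower than the departure of by-product from catalyst intermediate A at 14 h⁻¹, so release is the rate-limiting step there. Taken in series, the two give 1.86 h⁻¹.

Is that enough? At that pace we reckon 55.8 turnovers for the dawn flask in 30 h, while the substrate charge needs 364. With [substrate] held at the charge and by-product never returning, our figure for dawn is 15.3%, so dawn stops far short. Release has a higher barrier, 104 kJ mol⁻¹, than the side step and the catalyst loss, so its constant gains more on heating than theirs. We commit to midnight.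

The forecast also says midnight, with 0.017% for winter, 0.93% for summer, 14.2% for dawn and 71% for midnight. Its grounds: “well under one turnover at 50 °C, a few at 80 °C, about 50 at 110 °C, and a few hundred at 140 °C”. Our dawn figure stands above its number.

The simulation gives midnight, with 0.0161% for winter, 0.931% for summer, 14.2% for dawn and 71.7% for midnight, so the forecast is right. A midnight run with the return of catalyst intermediate C struck out gives 94.4%, which is 23 percentage points away from the forecast. In the midnight flask at 30.0 h, [substrate] stands at 11.1% of its charge, so the pairing ratio reckons 0.0559. The midnight flask holds 3.34% of catalyst intermediate C against 60.3% of catalyst intermediate B, a ratio of 0.0554. In the winter flask at 30.0 h, the pairing ratio reckons 0.504, and the 21.7% of catalyst intermediate C against 43.1% of catalyst intermediate B gives 0.503.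

The numbers of this flask belong to no real substance.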